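**Plan**
1. Daucane numbering is used for every compound: C1 is the quaternary ring-fusion carbon with the methyl group, C2–C4 lie in the cyclopentane, C5 is the ring-fusion CH, C6–C10 lie in the cycloheptene, and β is the face of the C1 methyl. The target is the trans-fused 2α,6α-diangelate of the 2α,4β,6α-triol.
2. Retrosynthesis cuts the two ester C–O bonds, then the C3–C4 bond of the cyclopentane (ring C1–C5). C3 is an isolated CH2 between oxygen-bearing C2 and the fully substituted C4 carbinol, so a C2 diazoketone carbenoid on C1 of the seven-membered ring can insert into the C4–H bond of an isopropyl carbinol ether on C5.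
3. The cycloheptene is then cut at C8=C9 (ring-closing metathesis), C1–CH3 and C1–C10 (lactone enolate alkylations), C6–C7 (methallylation of an aldehyde) and C5–C1 (alkylation of a β-hydroxy ester dianion).
4. Forward order: acyclic C11–C4–C5–C6 chain, a γ-lactone (C2 to O6) as template for quaternary C1, lactone opening, the seven-membered ring, the diazoketone, the five-membered ring, then redox adjustment and acylation.
5. Stereochemistry: C4 from asymmetric hydrogenation of a β-keto ester; C5 by anti alkylation of the chelated dianion; C6 by reagent-controlled methallylboration; C1 by methylation of the lactone enolate anti to the C5 and C6 substituents; C4 carried through the C–H insertion with retention; C2 by hydride delivery from the C4 hydroxyl.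

Key step: step 12

Remark: the dianion alkylation of step 2 is assumed to accept tert-butyl bromoacetate as it accepts allylic halides, and the methallylborane of the (+)-α-pinene series is taken to attack the Si face of C6 as it does with simple aliphatic aldehydes.

**Route**

Step 1
Reactants: 1 ethyl 4-methyl-3-oxopentanoate
Product: 2 ethyl (3S)-3-hydroxy-4-methylpentanoate
Conditions: H2 (50 atm), RuCl2[(R)-BINAP] (divalent ruthenium, 0.1 mol%), EtOH, 50 °C
Reagents that add atoms: none
Why: Noyori asymmetric hydrogenation of a β-keto ester, in which the (R)-BINAP catalyst reduces the ketone face that leads to the (S)-alcohol and so fixes C4, the carbinol carbon of the later C–H insertion.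

Step 2
Reactants: 2 ethyl (3S)-3-hydroxy-4-methylpentanoate; 3 tert-butyl bromoacetate
Product: 5 4-tert-butyl 1-ethyl (2R)-2-[(1R)-1-hydroxy-2-methylpropyl]butanedioate, via dilithium alkoxide enolate 4 (not isolated)
Conditions: LiN(iPr)2 (2.2 equiv), THF, −78 to −20 °C; then 3, DMPU, −78 to −30 °C
Reagents that add atoms: tert-butyl bromoacetate (3), BrCC(=O)OC(C)(C)C
Why: Fráter–Seebach alkylation, in which the lithium-chelated alkoxide enolate is attacked on the face away from the isopropyl group so that C5 is set anti to the C4 oxygen, while the tert-butyl ester keeps the C4 alkoxide from lactonising.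

Step 3
Reactants: 5 4-tert-butyl 1-ethyl (2R)-2-[(1R)-1-hydroxy-2-methylpropyl]butanedioate
Product: 6 4-tert-butyl 1-ethyl (2R)-2-[(1R)-1-(methoxymethoxy)-2-methylpropyl]butanedioate
Conditions: MOMCl, iPr2NEt, nBu4NI (cat.), CH2Cl2, 0 to 40 °C
Reagents that add atoms: chloromethyl methyl ether, COCCl
Why: Iodide-assisted O-alkylation of a hindered secondary alcohol under amine base leaves both esters untouched and installs the small ether that will activate the C4–H bond toward the carbenoid.

Step 4
Reactants: 6 4-tert-butyl 1-ethyl (2R)-2-[(1R)-1-(methoxymethoxy)-2-methylpropyl]butanedioate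
Product: 7 tert-butyl (3R,4R)-3-formyl-4-(methoxymethoxy)-5-methylhexanoate
Conditions: iBu2AlH (1.1 equiv), CH2Cl2, −78 °C; aq. potassium sodium tartrate
Reagents that add atoms: none
Why: Partial reduction of the ethyl ester stops at the aldehyde because the aluminium hemiacetal, chelated by the β-MOM ether, survives at −78 °C until work-up, and the tert-butyl ester reacts much more slowly.

Step 5
Reactants: 7 tert-butyl (3R,4R)-3-formyl-4-(methoxymethoxy)-5-methylhexanoate; 8 2-methylallylmagnesium chloride
Product: 9 tert-butyl (3S,4R)-3-[(1S)-1-hydroxy-3-methylbut-3-en-1-yl]-4-(methoxymethoxy)-5-methylhexanoate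
Conditions: (−)-Ipc2BOMe (from (+)-α-pinene), 8, Et2O, −78 °C to rt; then 7, −78 °C; then NaOH, H2O2, 0 °C to rt
Reagents that add atoms: 2-methylallylmagnesium chloride (8), CC(=C)C[Mg]Cl
Why: Brown methallylboration through a closed Zimmerman–Traxler chair, in which the diisopinocampheylborane of the (+)-α-pinene series adds to the Si face of C6 under reagent control and should give the (S)-carbinol (5,6-anti, 4,6-syn) against the Felkin preference of the aldehyde.

Step 6
Reactants: 9 tert-butyl (3S,4R)-3-[(1S)-1-hydroxy-3-methylbut-3-en-1-yl]-4-(methoxymethoxy)-5-methylhexanoate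
Product: 10 (4S,5S)-4-[(1R)-1-(methoxymethoxy)-2-methylpropyl]-5-(2-methylprop-2-en-1-yl)oxolan-2-one
Conditions: NaH (0.2 equiv), THF, 0 °C to rt
Reagents that add atoms: none
Why: Alkoxide-catalysed intramolecular transesterification (5-exo-trig) of the γ-hydroxy tert-butyl ester touches no stereocentre and gives the cis-4,5-disubstituted γ-lactone that serves as template for C1.

Step 7
Reactants: 10 (4S,5S)-4-[(1R)-1-(methoxymethoxy)-2-methylpropyl]-5-(2-methylprop-2-en-1-yl)oxolan-2-one; 11 allyl bromide
Product: 13 (3S,4S,5S)-4-[(1R)-1-(methoxymethoxy)-2-methylpropyl]-5-(2-methylprop-2-en-1-yl)-3-(prop-2-en-1-yl)oxolan-2-one, via lithium enolate 12 (not isolated)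
Conditions: LiN(iPr)2 (1.05 equiv), THF, −78 °C; then 11, −78 to −40 °C
Reagents that add atoms: allyl bromide (11), C=CCBr
Why: Alkylation of the lactone lithium enolate with an allylic halide occurs anti to the C5 side chain, and the C1 configuration at this stage does not matter because C1 is enolised again in step 8.

Step 8
Reactants: 13 (3S,4S,5S)-4-[(1R)-1-(methoxymethoxy)-2-methylpropyl]-5-(2-methylprop-2-en-1-yl)-3-(prop-2-en-1-yl)oxolan-2-one; 14 iodomethane
Product: 16 (3R,4S,5S)-4-[(1R)-1-(methoxymethoxy)-2-methylpropyl]-3-methyl-5-(2-methylprop-2-en-1-yl)-3-(prop-2-en-1-yl)oxolan-2-one, via lithium enolate 15 (not isolated)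
Conditions: LiN(iPr)2 (1.2 equiv), THF, −78 °C; then 14, DMPU, −78 to −20 °C
Reagents that add atoms: iodomethane (14), CI
Why: In this second lactone enolate alkylation iodomethane approaches the face opposite the cis C5 and C6 substituents, so the methyl group ends trans and the allyl group cis to the C5 side chain, which is the C1 configuration of the target (the reverse order of alkylation would give the C1 epimer).

Step 9
Reactants: 16 (3R,4S,5S)-4-[(1R)-1-(methoxymethoxy)-2-methylpropyl]-3-methyl-5-(2-methylprop-2-en-1-yl)-3-(prop-2-en-1-yl)oxolan-2-one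
Product: 19 (2R,3R,4S)-4-[(tert-butyldimethylsilyl)oxy]-3-[(1R)-1-(methoxymethoxy)-2-methylpropyl]-2,6-dimethyl-2-(prop-2-en-1-yl)hept-6-enoic acid, via potassium hydroxy carboxylate 17 (not isolated), via silyl ester silyl ether 18 (not isolated)
Conditions: KOH, MeOH/H2O, 65 °C, evaporate; TBSOTf (3 equiv), 2,6-lutidine, CH2Cl2, −40 to 0 °C; K2CO3, MeOH/THF/H2O, rt
Reagents that add atoms: potassium hydroxide, [K+].[OH-]; tert-butyldimethylsilyl trifluoromethanesulfonate, CC(C)(C)[Si](C)(C)OS(=O)(=O)C(F)(F)F
Why: Saponification of the γ-lactone, silylation of both oxygens of the hydroxy carboxylate with the fast silyl triflate before the ring can close again, and selective cleavage of the labile silyl ester affect no stereocentre and leave the C6 oxygen as its TBS ether.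

Step 10
Reactants: 19 (2R,3R,4S)-4-[(tert-butyldimethylsilyl)oxy]-3-[(1R)-1-(methoxymethoxy)-2-methylpropyl]-2,6-dimethyl-2-(prop-2-en-1-yl)hept-6-enoic acid
Product: 20 (1R,6S,7R)-6-[(tert-butyldimethylsilyl)oxy]-7-[(1R)-1-(methoxymethoxy)-2-methylpropyl]-1,4-dimethylcyclohept-3-ene-1-carboxylic acid
Conditions: second-generation Grubbs catalyst RuCl2(=CHPh)(H2IMes)(PCy3) (5 mol%), CH2Cl2 (5 mM), 40 °C
Reagents that add atoms: none
Why: Ring-closing metathesis of the allyl and methallyl groups, helped by the Thorpe–Ingold effect of quaternary C1, forms the trisubstituted C8=C9 alkene of the cycloheptene with loss of ethene and tolerates the free acid and both ethers.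

Step 11
Reactants: 20 (1R,6S,7R)-6-[(tert-butyldimethylsilyl)oxy]-7-[(1R)-1-(methoxymethoxy)-2-methylpropyl]-1,4-dimethylcyclohept-3-ene-1-carboxylic acid; 21 diazomethane
Product: 23 2-diazo-1-[(1R,6S,7R)-6-[(tert-butyldimethylsilyl)oxy]-7-[(1R)-1-(methoxymethoxy)-2-methylpropyl]-1,4-dimethylcyclohept-3-en-1-yl]ethan-1-one, via acid chloride 22 (not isolated)
Conditions: Me2C=C(Cl)NMe2, CH2Cl2, 0 °C; then 21 (excess), Et2O, 0 °C to rt
Reagents that add atoms: diazomethane (21), C=[N+]=[N-]
Why: The Ghosez chloroenamine makes the acid chloride without free HCl and, kept cold, before either ether oxygen can cyclise onto it; acylation of diazomethane (the first stage of an Arndt–Eistert sequence) then gives the diazoketone, and the quaternary α-carbon excludes ketene formation.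

Step 12
Reactants: 23 2-diazo-1-[(1R,6S,7R)-6-[(tert-butyldimethylsilyl)oxy]-7-[(1R)-1-(methoxymethoxy)-2-methylpropyl]-1,4-dimethylcyclohept-3-en-1-yl]ethan-1-one
Product: 24 4β-(methoxymethoxy)-6α-[(tert-butyldimethylsilyl)oxy]dauc-8-en-2-one
Conditions: Rh2(O2CC3F7)4 (divalent rhodium, 1 mol%), CH2Cl2, rt, slow addition of 23
Reagents that add atoms: none
Why: Loss of N2 gives an electrophilic dirhodium carbenoid at C3 that inserts into the C4–H bond in one concerted, asynchronous step with hydride-like transfer through a six-centre transition state (C3, C2, C1, C5, C4, H); the closest known reaction type is the dirhodium carboxylate-catalysed 1,5 C–H insertion of α-diazoketones next to an ether oxygen. The cyclopentanone (ring C1–C5) closes by forming C3–C4, a 1,5 insertion that is preferred over four- and six-membered alternatives. The new fully substituted stereocentre C4 forms with retention, so its configuration is the one set by the hydrogenation of step 1, and the trans ring fusion is inherited from the trans C1/C5 relationship fixed in steps 2 and 8. The step needs C4–H insertion to win over cyclopropanation of C8=C9, oxonium ylide formation at the MOM oxygen and insertion into C6–H. The substrate secures this because C4–H is tertiary and activated by the ether oxygen, it should sit gauche to C1 in the rotamer that places the isopropyl group anti to the quaternary carbon, the equatorial acyl group points away from the alkene, and C6–H lies on the face opposite the acyl group. The perfluorobutyrate ligands further tilt the carbenoid toward insertion into electron-rich C–H bonds and away from alkene addition.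

Step 13
Reactants: 24 4β-(methoxymethoxy)-6α-[(tert-butyldimethylsilyl)oxy]dauc-8-en-2-one
Product: 26 4β-hydroxy-6α-[(tert-butyldimethylsilyl)oxy]dauc-8-en-2-one, via bromomethyl ether 25 (not isolated)
Conditions: Me2BBr (3 equiv), CH2Cl2, −78 °C; then aq. NaHCO3/THF
Reagents that add atoms: none
Why: Me2BBr cleaves the MOM acetal at −78 °C by bromide attack on the boron-activated OCH2O carbon and the bromomethyl ether is hydrolysed on work-up, so the tertiary C4–O bond is never ionised, the β-alkoxy ketone should not eliminate and the secondary TBS ether stays.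

Step 14
Reactants: 26 4β-hydroxy-6α-[(tert-butyldimethylsilyl)oxy]dauc-8-en-2-one
Product: 27 6α-[(tert-butyldimethylsilyl)oxy]dauc-8-ene-2α,4β-diol
Conditions: Me4NBH(OAc)3, MeCN/AcOH (1:1), −20 °C to rt
Reagents that add atoms: none
Why: Evans–Saksena reduction, in which acetate exchange binds the borohydride to the C4 hydroxyl and hydride is delivered intramolecularly to the β face of C2, which should give the 2α-alcohol (1,3-anti to the 4β-hydroxyl) despite the neighbouring β-methyl group.

Step 15
Reactants: 27 6α-[(tert-butyldimethylsilyl)oxy]dauc-8-ene-2α,4β-diol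
Product: 28 dauc-8-ene-2α,4β,6α-triol
Conditions: nBu4NF, THF, rt to 50 °C
Reagents that add atoms: none
Why: Fluoride cleaves the Si–O bond of the secondary silyl ether, and with the ketone already reduced the basic reagent can no longer cause retro-aldol cleavage.

Step 16
Reactants: 28 dauc-8-ene-2α,4β,6α-triol; 29 angelic acid
Product: 31 2α,6α-bis[(Z)-2-methylbut-2-enoyloxy]dauc-8-en-4β-ol, via mixed anhydride 30 (not isolated)
Conditions: 29, 2,4,6-Cl3C6H2COCl, Et3N, toluene, rt; then 28, toluene, 80 °C
Reagents that add atoms: angelic acid (29), C/C=C(/C)C(=O)O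
Why: Yamaguchi-type esterification through the angelic 2,4,6-trichlorobenzoic mixed anhydride, run without DMAP, should acylate the two secondary alcohols without Z-to-E isomerisation to the tiglate, while the tertiary C4 hydroxyl is too hindered to react.

**Compound list**
1 | ethyl 4-methyl-3-oxopentanoate | CCOC(=O)CC(=O)C(C)C | starting material
2 | ethyl (3S)-3-hydroxy-4-methylpentanoate | CCOC(=O)C[C@H](O)C(C)C | intermediate
3 | tert-butyl bromoacetate | BrCC(=O)OC(C)(C)C | starting material
4 | dilithium alkoxide enolate of 2 (chelated) | CCO/C([O-])=C/[C@H]([O-])C(C)C.[Li+].[Li+] | intermediate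
5 | 4-tert-butyl 1-ethyl (2R)-2-[(1R)-1-hydroxy-2-methylpropyl]butanedioate | CCOC(=O)[C@H](CC(=O)OC(C)(C)C)[C@H](O)C(C)C | intermediate
6 | 4-tert-butyl 1-ethyl (2R)-2-[(1R)-1-(methoxymethoxy)-2-methylpropyl]butanedioate | CCOC(=O)[C@H](CC(=O)OC(C)(C)C)[C@H](OCOC)C(C)C | intermediate
7 | tert-butyl (3R,4R)-3-formyl-4-(methoxymethoxy)-5-methylhexanoate | O=C[C@H](CC(=O)OC(C)(C)C)[C@H](OCOC)C(C)C | intermediate
8 | 2-methylallylmagnesium chloride | CC(=C)C[Mg]Cl | starting material
9 | tert-butyl (3S,4R)-3-[(1S)-1-hydroxy-3-methylbut-3-en-1-yl]-4-(methoxymethoxy)-5-methylhexanoate | CC(=C)C[C@H](O)[C@H](CC(=O)OC(C)(C)C)[C@H](OCOC)C(C)C | intermediate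
10 | (4S,5S)-4-[(1R)-1-(methoxymethoxy)-2-methylpropyl]-5-(2-methylprop-2-en-1-yl)oxolan-2-one (4,5-cis) | O=C1C[C@H]([C@H](OCOC)C(C)C)[C@H](CC(C)=C)O1 | intermediate
11 | allyl bromide | C=CCBr | starting material
12 | lithium enolate of lactone 10 | [Li+].[O-]C1=C[C@H]([C@H](OCOC)C(C)C)[C@H](CC(C)=C)O1 | intermediate
13 | (3S,4S,5S)-4-[(1R)-1-(methoxymethoxy)-2-methylpropyl]-5-(2-methylprop-2-en-1-yl)-3-(prop-2-en-1-yl)oxolan-2-one | O=C1[C@@H](CC=C)[C@H]([C@H](OCOC)C(C)C)[C@H](CC(C)=C)O1 | intermediate
14 | iodomethane | CI | starting material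
15 | lithium enolate of lactone 13 | [Li+].[O-]C1=C(CC=C)[C@H]([C@H](OCOC)C(C)C)[C@H](CC(C)=C)O1 | intermediate
16 | (3R,4S,5S)-4-[(1R)-1-(methoxymethoxy)-2-methylpropyl]-3-methyl-5-(2-methylprop-2-en-1-yl)-3-(prop-2-en-1-yl)oxolan-2-one | O=C1[C@](C)(CC=C)[C@H]([C@H](OCOC)C(C)C)[C@H](CC(C)=C)O1 | intermediate
17 | potassium (2R,3S,4S)-4-hydroxy-3-[(1R)-1-(methoxymethoxy)-2-methylpropyl]-2,6-dimethyl-2-(prop-2-en-1-yl)hept-6-enoate | [K+].[O-]C(=O)[C@](C)(CC=C)[C@H]([C@H](OCOC)C(C)C)[C@@H](O)CC(C)=C | intermediate
18 | tert-butyldimethylsilyl ester of acid 19 | CC(C)(C)[Si](C)(C)OC(=O)[C@](C)(CC=C)[C@H]([C@H](OCOC)C(C)C)[C@@H](O[Si](C)(C)C(C)(C)C)CC(C)=C | intermediate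
19 | (2R,3R,4S)-4-[(tert-butyldimethylsilyl)oxy]-3-[(1R)-1-(methoxymethoxy)-2-methylpropyl]-2,6-dimethyl-2-(prop-2-en-1-yl)hept-6-enoic acid | OC(=O)[C@](C)(CC=C)[C@H]([C@H](OCOC)C(C)C)[C@@H](O[Si](C)(C)C(C)(C)C)CC(C)=C | intermediate
20 | (1R,6S,7R)-6-[(tert-butyldimethylsilyl)oxy]-7-[(1R)-1-(methoxymethoxy)-2-methylpropyl]-1,4-dimethylcyclohept-3-ene-1-carboxylic acid | OC(=O)[C@]1(C)CC=C(C)C[C@H](O[Si](C)(C)C(C)(C)C)[C@H]1[C@H](OCOC)C(C)C | intermediate
21 | diazomethane | C=[N+]=[N-] | starting material
22 | acid chloride of 20 | ClC(=O)[C@]1(C)CC=C(C)C[C@H](O[Si](C)(C)C(C)(C)C)[C@H]1[C@H](OCOC)C(C)C | intermediate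
23 | 2-diazo-1-[(1R,6S,7R)-6-[(tert-butyldimethylsilyl)oxy]-7-[(1R)-1-(methoxymethoxy)-2-methylpropyl]-1,4-dimethylcyclohept-3-en-1-yl]ethan-1-one | [N-]=[N+]=CC(=O)[C@]1(C)CC=C(C)C[C@H](O[Si](C)(C)C(C)(C)C)[C@H]1[C@H](OCOC)C(C)C | intermediate
24 | 4β-(methoxymethoxy)-6α-[(tert-butyldimethylsilyl)oxy]dauc-8-en-2-one (trans-fused; 1β-CH3; 5α-H) | O=C1C[C@@](OCOC)(C(C)C)[C@@H]2[C@@H](O[Si](C)(C)C(C)(C)C)CC(C)=CC[C@@]12C | intermediate
25 | 4β-(bromomethoxy)-6α-[(tert-butyldimethylsilyl)oxy]dauc-8-en-2-one | O=C1C[C@@](OCBr)(C(C)C)[C@@H]2[C@@H](O[Si](C)(C)C(C)(C)C)CC(C)=CC[C@@]12C | intermediate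
26 | 4β-hydroxy-6α-[(tert-butyldimethylsilyl)oxy]dauc-8-en-2-one | O=C1C[C@@](O)(C(C)C)[C@@H]2[C@@H](O[Si](C)(C)C(C)(C)C)CC(C)=CC[C@@]12C | intermediate
27 | 6α-[(tert-butyldimethylsilyl)oxy]dauc-8-ene-2α,4β-diol | O[C@H]1C[C@@](O)(C(C)C)[C@@H]2[C@@H](O[Si](C)(C)C(C)(C)C)CC(C)=CC[C@@]12C | intermediate
28 | dauc-8-ene-2α,4β,6α-triol | O[C@H]1C[C@@](O)(C(C)C)[C@@H]2[C@@H](O)CC(C)=CC[C@@]12C | intermediate
29 | angelic acid, (Z)-2-methylbut-2-enoic acid | C/C=C(/C)C(=O)O | starting material
30 | (Z)-2-methylbut-2-enoic 2,4,6-trichlorobenzoic anhydride | C/C=C(/C)C(=O)OC(=O)c1c(Cl)cc(Cl)cc1Cl | intermediate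
31 | 2α,6α-bis[(Z)-2-methylbut-2-enoyloxy]dauc-8-en-4β-ol (CNP0303897.1) | C/C=C(/C)C(=O)O[C@H]1CC(C)=CC[C@@]2(C)[C@@H](OC(=O)/C(C)=C\C)C[C@@](O)(C(C)C)[C@H]12 | target

**Step count**
Total steps: 16. Longest linear sequence: 16 steps (1 to 31).

**Steps most likely to fail**

Step 12. The carbenoid may add to the C8=C9 double bond (intramolecular cyclopropanation) or attack the MOM oxygen (oxonium ylide formation and rearrangement) faster than it inserts into C4–H. The fallback makes the C3–C4 bond as an aldol bond, without a carbene, and sets out from acid 20. CH3Li (2.5 equiv) converts 20 into the methyl ketone F1. Me2BBr then frees the C4 hydroxyl to give the hydroxy ketone F2, and Dess–Martin periodinane oxidises it to the 1,4-diketone F3. Kinetic deprotonation of the methyl group with LiN(SiMe3)2 at −78 °C and intramolecular aldol addition of C3 to the C4 ketone close the cyclopentane and rejoin the route at β-hydroxy ketone 26. In this variant the C4 configuration rests on the facial selectivity of the aldol addition, which is not secured; equilibration through the reversible aldol should favour the less crowded isomer with the isopropyl group cis to H-5.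

Step 9. Ring closure of the γ-hydroxy carboxylate, or of its silyl ester, back to lactone 16 may outrun silylation of the C6 hydroxyl. The fallback sets out from lactone 16 and opens it reductively with LiAlH4 to the diol F4, which cannot relactonise. TBSOTf/2,6-lutidine gives the bis-silyl ether F5. HF·pyridine buffered with pyridine removes the primary silyl ether selectively to give the primary alcohol F6. Oxidation with PhI(OAc)2/TEMPO and then NaClO2 returns to acid 19.

Step 5. Facial selectivity may be poor because the reagent has to overrule the Felkin preference of the α-branched aldehyde (a mismatched pair), and C5 of the aldehyde may epimerise. The fallback sets out from aldehyde 7 and sets C6 by ketone reduction instead. Reagent 8 is added without stereocontrol to give the C6-epimeric alcohols F7, and Dess–Martin periodinane gives the β,γ-unsaturated ketone F8. Corey–Bakshi–Shibata reduction with (R)-2-methyl-CBS-oxazaborolidine and catecholborane at −78 °C, with the branched C5 side as the large group, should set the (S)-carbinol and return to 9.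

Further compounds
F1 | step 12 | methyl ketone of acid 20 (COCH3 in place of COOH) | CC(=O)[C@]1(C)CC=C(C)C[C@H](O[Si](C)(C)C(C)(C)C)[C@H]1[C@H](OCOC)C(C)C
F2 | step 12 | hydroxy ketone from F1 (free C4–OH in place of the MOM ether) | CC(=O)[C@]1(C)CC=C(C)C[C@H](O[Si](C)(C)C(C)(C)C)[C@H]1[C@H](O)C(C)C
F3 | step 12 | 1,4-diketone from F2 (C4 carbinol oxidised to the isopropyl ketone) | CC(=O)[C@]1(C)CC=C(C)C[C@H](O[Si](C)(C)C(C)(C)C)[C@H]1C(=O)C(C)C
F4 | step 9 | (2R,3S,4S)-3-[(1R)-1-(methoxymethoxy)-2-methylpropyl]-2,6-dimethyl-2-(prop-2-en-1-yl)hept-6-ene-1,4-diol | OC[C@](C)(CC=C)[C@H]([C@H](OCOC)C(C)C)[C@@H](O)CC(C)=C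
F5 | step 9 | 1,4-bis(tert-butyldimethylsilyl) ether of F4 | CC(C)(C)[Si](C)(C)OC[C@](C)(CC=C)[C@H]([C@H](OCOC)C(C)C)[C@@H](O[Si](C)(C)C(C)(C)C)CC(C)=C
F6 | step 9 | primary alcohol from F5 (C6 silyl ether kept) | OC[C@](C)(CC=C)[C@H]([C@H](OCOC)C(C)C)[C@@H](O[Si](C)(C)C(C)(C)C)CC(C)=C
F7 | step 5 | C6-epimeric mixture of alcohol 9 | CC(=C)CC(O)[C@H](CC(=O)OC(C)(C)C)[C@H](OCOC)C(C)C
F8 | step 5 | tert-butyl (3R,4R)-4-(methoxymethoxy)-5-methyl-3-(3-methylbut-3-enoyl)hexanoate | CC(=C)CC(=O)[C@H](CC(=O)OC(C)(C)C)[C@H](OCOC)C(C)C
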